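In a one-step world electrophile and nucleophile give target one to one, so each added portion of nucleophile would buy the same portion of target. Here are the runs and what is asked.

common to all: electrophile 0.30 M
- larch: nucleophile 0.18 M; protic impurity 0.060 M; run made earlier
- birch: nucleophile 0.29 M; protic impurity 0.060 M; run made earlier
- theta: nucleophile 0.280 M; protic impurity 0.0600 M; time 10 d
- alpha: nucleophile 0.370 M; protic impurity 0.0600 M; time 10 d
- gamma: nucleophile 0.480 M; protic impurity 0.0600 M; time 10 d

- larch (time / d: electrophile / %, target / %): 0.333: 77, 28; 1.04: 77, 24; 1.67: 76, 26; 2.50: 74, 24; 4.00: 75, 28; 5.00: 74, 26
- birch (time / d: electrophile / %, target / %): 0.417: 55, 42; 0.625: 57, 47; 1.04: 59, 37; 1.67: 58, 44; 3.00: 58, 42; 5.00: 62, 44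

(each reading ± 2 percentage points)

- a reading or a percentage of target counts all its forms, free or not

- part of the electrophile that has reacted at the end, theta
- part of the electrophile that has reacted at the end, alpha
- part of the electrophile that has reacted at the end, gamma
- what raising the concentration of nucleophile from its lowest to its highest value here does to the part of the electrophile that has reacted (changes below 5 percentage points count as none) (it rises / it falls / no change)

Within the scatter, larch and birch both read flat from their first samples, so I set time aside and compare their plateaus. Mean target reads 26.0% in larch and 42.7% in birch. Dividing the added nucleophile by the added target gives a reading of 2.20 nucleophile per target, so I take two, not one. I also let the protic impurity claim one nucleophile each, and fold the charges into one number: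

Y = (c(nucleophile) − c(protic impurity)) / (2 · c(electrophile))

theta 36.7%, alpha 51.7%, gamma 70.0%

I call Y the reach: the share of the electrophile that the nucleophile, as limiting reagent, can pay for at two per target once the impurity has taken its claim. Time has dropped out of it.

Is one number enough? Larch has a reach of 20.0% and birch 38.3%, and their readings stand 6 percentage points and 4.4 points higher. That suggests the impurity had not taken its whole claim by 5.00 d. So I expect each answer at its reach or a few points above, rising from theta to gamma.

The forecast says 41.5% (38% to 45%), 54% (49% to 60%) and 66% (58% to 77%), and that the reacted part it rises. Its ground is: “I favour equilibrium but lean slightly upward.” My reach differs from it most at theta, where I have 36.7%, which is 4.8 points below the forecast's value and under the low end of its range.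

The flask gives 38.8%, 52.3% and 69.4%, and the reacted part it rises by 31 points.

    nucleophile + protic impurity → quenched reagent (k = 0.0230 L mol⁻¹ min⁻¹)
    nucleophile + acid set free ⇌ protonated nucleophile, settled at all times (K = 24000 L mol⁻¹)
    electrophile + nucleophile ⇌ acid set free + target (K = 0.430, k = 0.0190 L mol⁻¹ min⁻¹)
    crystals ⇌ target, rate k4*(cs4 - [target]) while solid is left; crystals form when [target] > cs4 (solubility = 0.210 M, k = 0.00900 min⁻¹)

At 10 d theta is not quite at rest: 22% of its protic impurity remains, and by 100 d that falls to 0.0139% while the reacted part sinks from 38.8% to 36.6%, against a reach of 36.7%. Alpha goes from 52.3% to 51.3%, against 51.7%. Gamma, with 2.7% of its impurity left, ends at 69.1%, against 70.0%, and the longer run changes it very little. A further flask like gamma but with 1.2 M of electrophile has a reach of 17.5% and gives 18.5% at 10.0 d, with 38% of its protic impurity still there.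

The readings come from a simulation from invented constants; scatter was added.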